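The readings stem from a simulated flask with made-up constants; noise was put on by code.

Early in a run, substrate passes to intermediate and target follows, first order in intermediate on the proposed steps, and I expect heat to speed that stretch. Your hunch that the hottest flask ends richest in target carries that stretch through to the end, and I wouldn't. The second step also runs back, through target and by-product together, so late in a run you should watch one gauge.

| setting | delta | alpha | autumn | winter | midnight |
|---|---|---|---|---|---|
| substrate | 0.50 M | 0.50 M | 0.50 M | 0.50 M | 0.50 M |
| reagent | 0.25 M | 1 M | 0.500 M | 0.500 M | 0.500 M |
| temperature | 24 °C | 33 °C | 20 °C | 28 °C | 36 °C |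
| remark | run made earlier | run made earlier |  |  |  |
| time |  |  | 2.5 d | 2.5 d | 2.5 d |

delta run (percent of the substrate charged)

| time / d | substrate / % | target / % | intermediate / % |
|---|---|---|---|
| 0.333 | 56 | 0 | 23 |
| 0.833 | 37 | 9 | 26 |
| 1.67 | 29 | 16 | 18 |
| 2.50 | 18 | 24 | 18 |

alpha run (percent of the substrate charged)

| time / h | substrate / % | target / % | intermediate / % |
|---|---|---|---|
| 8.00 | 10 | 33 | 50 |
| 15.0 | 6 | 42 | 41 |
| 25.0 | 7 | 44 | 39 |
| 30.0 | 8 | 48 | 38 |

(readings scatter by 2 percentage points)

- in percentages every species weighs as the substrate in it: one self-condensation product counts as two
- steps that have been proposed: substrate + reagent <-> intermediate; intermediate <-> target + by-product; 2 substrate -> self-condensation product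

1. which of these there is most of at the end, counted by the substrate in it, autumn (substrate / target / intermediate)
2. which of these there is most of at the end, counted by the substrate in it, winter (substrate / target / intermediate)
3. which of these there is most of at the end, counted by the substrate in it, midnight (substrate / target / intermediate)
4. amount of the one of these that there is most of at the end, in percent of the substrate charged, autumn
5. amount of the one of these that there is most of at the end, in percent of the substrate charged, winter
6. amount of the one of these that there is most of at the end, in percent of the substrate charged, midnight

Target and by-product are born one for one, so at this shared substrate charge the gauge, in fractions of the charge, is Q, target squared over intermediate: the reaction quotient of the second step. Alpha's last two readings of Q average 0.551, and I take that reading as the balance value, at every temperature, as a rough assumption. Delta's last reading gives Q = 0.320, less than that, so I read delta as still short of balance. Target leads intermediate exactly where Q exceeds target's own fraction.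

For the split I need target plus intermediate. Equal charges lie between delta and alpha, so I take the mean of their last readings, 64.0%. Winter and midnight are warmer than delta, so as a second rough assumption I put them at balance, which gives target 37.9% and intermediate 26.1%. Autumn is cooler than delta, so I give it the mean Q of delta's last two readings, 0.231, which gives target 28.6% and intermediate 35.4%.

The forecast, which calls winter “almost a tie”, has intermediate at 34% in autumn, target at 33% in winter and target at 38% at midnight, parting from me on the size of winter's target.

The flasks give intermediate at 37.9% in autumn, target at 37.5% in winter and target at 35.1% at midnight.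

    substrate + reagent ⇌ intermediate (K = 17.0 M⁻¹, k = 5.30 × 10⁻⁵ M⁻¹ s⁻¹, Ea = 77.0 kJ mol⁻¹, ΔH = −25.0 kJ mol⁻¹)
    intermediate ⇌ target + by-product (K = 0.260 M, k = 3.60 × 10⁻⁶ s⁻¹, Ea = 112 kJ mol⁻¹, ΔH = 2.00 kJ mol⁻¹)
    2 substrate → self-condensation product (k = 7.50 × 10⁻⁶ M⁻¹ s⁻¹, Ea = 81.0 kJ mol⁻¹)
    (constants at 20 °C)

In autumn the half-life of intermediate by its forward path to target alone is 2.2 d against a run of 2.5 d, and at the end intermediate is made at 0.238 of the rate at which it is used up, each step taken net. At the end, autumn's Q stands at 35.8% of the value I read off alpha, winter's at 95.5% and midnight's at 99.9%. The autumn flask read at 6.00 d has Q at 87.6% of that reading, and there target stands above intermediate, at 37.6%.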